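The isopropyl-bearing cyclopentane of the norbornane (quaternary bridgehead, CH–i-Pr, CH2, CH bridgehead, bridging CH) is traced back to a six-membered ring in which the future isopropyl carbon still lies between the quaternary bridgehead and the CH that later carries it. A trivalent-iodine induced oxidative ring contraction moves the quaternary carbon onto that CH: in one operation the bicyclo[3.2.1]octene becomes the bicyclo[2.2.1]heptane, the extruded carbon appears as an exo methyl ketone (later isopropyl) and the CH–i-Pr stereocentre is set. The precursor, a bridged 1-methylcyclohexene, is made by ring-closing metathesis on a cyclopentanone annulated to (S)-Wieland–Miescher ketone, whose ring A is first given the equatorial bromide and the tertiary carbinol.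

Key step: step 11

Remark (locants and one assumption): C1 = CHBr, C4 = C(CH3)OH, C5/C10 = ring fusion (ring A = C1–C5, C10; ring B = C5–C10), C7 = quaternary bridgehead, C6 = one-carbon bridge, C11 = CH carrying the isopropyl carbon C16, C12 = CH2, C13 = CH bridgehead, C14 = CHOH, C15 = CH2; exo means on the side of C6; 2-nitropropene is assumed to be purchasable (otherwise made from 2-nitropropan-1-ol).

Step 1
Reactants: 1 (S)-Wieland–Miescher ketone
Product: 4 hydroxy enone (C1 hydroxyl axial and trans to the C10 methyl), via dienamine 2 (not isolated), via dienamine alcohol 3 (not isolated)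
Conditions: pyrrolidine, PhH, reflux (−H2O); then LiBH(s-Bu)3, THF, −78 °C; then AcOH, NaOAc, H2O, rt
Reagents that add atoms: water, O
Why: Temporary dienamine protection: only the conjugated C7 ketone condenses with pyrrolidine, so the bulky borohydride should reduce the free C1 ketone from the equatorial direction to the axial alcohol (trans to the C10 methyl), and the acetate buffer then hydrolyses the dienamine back to the enone.

Step 2
Reactants: 4 hydroxy enone
Product: 5 bromo enone (C1 bromine equatorial, cis to the C10 methyl)
Conditions: CBr4, P(n-C8H17)3, PhMe, 70 °C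
Reagents that add atoms: carbon tetrabromide, BrC(Br)(Br)Br
Why: Appel reaction: bromide displaces the alkoxyphosphonium group of the axial alcohol with inversion, which places bromine equatorial, and the trialkylphosphine in a non-ionising solvent should keep this neopentylic centre from eliminating or rearranging.

Step 3
Reactants: 5 bromo enone
Product: 6 methylene dienone (exocyclic CH2 on C4)
Conditions: CH2(OEt)2, POCl3, NaOAc, CHCl3, reflux
Reagents that add atoms: formaldehyde diethyl acetal, CCOCOCC
Why: Vinylogous Mannich-type γ-methylenation: the dienol ether formed in situ is attacked at C4 by the ethoxymethyl cation and loss of ethanol leaves the exocyclic methylene in conjugation with the enone, as known for steroidal 3-keto-4-enes.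

Step 4
Reactants: 6 methylene dienone
Product: 8 tertiary alcohol (C4 hydroxyl axial and cis to the C10 methyl), via hydroperoxide 7 (not isolated)
Conditions: Co(acac)2 (cat.), PhSiH3, O2 (1 atm), i-PrOH/CH2Cl2, 0 °C to rt; then PPh3
Reagents that add atoms: dioxygen, O=O
Why: Mukaiyama hydration: hydrogen-atom transfer to the terminal CH2 gives the tertiary, enone-conjugated C4 radical, which should take up O2 at C4 from the axial face syn to the C10 methyl (the stereoelectronically preferred direction known from C6 of steroidal enones), and the phosphine reduces the hydroperoxide.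

Step 5
Reactants: 8 tertiary alcohol
Product: 9 triethylsilyl ether
Conditions: Et3SiOTf, 2,6-lutidine, CH2Cl2, 0 °C
Reagents that add atoms: triethylsilyl trifluoromethanesulfonate, CC[Si](CC)(CC)OS(=O)(=O)C(F)(F)F
Why: Silylation of the hindered tertiary alcohol with the silyl triflate shields it from the Lewis acid of step 6.

Step 6
Reactants: 9 triethylsilyl ether
Product: 12 hydroxy 1,4-diketone (trans-decalin; C6 2-oxopropyl equatorial), via silyl enol ether 10 (not isolated), via silyl nitronate 11 (not isolated)
Conditions: RhCl(PPh3)3 (cat.), Et3SiH, PhH, 60 °C; then 2-nitropropene, SnCl4, CH2Cl2, −78 °C; then 2 M HCl, THF, 40 °C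
Reagents that add atoms: 2-nitropropene, CC(=C)[N+](=O)[O-]; water, O
Why: 1,4-Hydrosilylation delivers hydrogen to C5 from the face opposite the C10 methyl and the C4 silyloxy group (trans ring fusion) and fixes the enol ether towards C6, whose Mukaiyama–Michael addition to the nitroalkene followed by Nef hydrolysis should give the 1,4-diketone with the epimerisable C6 side chain equatorial, the acid also removing the silyl ether.

Step 7
Reactants: 12 hydroxy 1,4-diketone
Product: 13 tricyclic cyclopentenone (C14=O, C15=C7; H-6 trans to H-5)
Conditions: KOH, MeOH, 50 °C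
Reagents that add atoms: none
Why: Intramolecular aldol condensation of the methyl ketone (C15) onto the C7 carbonyl closes the cyclopentenone, and the γ-carbon C6 equilibrates under base to the more stable epimer with H-6 axial and trans to H-5.

Step 8
Reactants: 13 tricyclic cyclopentenone
Product: 14 allyl cyclopentenone (allyl on C13, cis to H-6)
Conditions: LiN(i-Pr)2 (2.2 equiv), THF, −78 °C; allyl bromide, −78 to −20 °C
Reagents that add atoms: allyl bromide, C=CCBr
Why: Kinetic α′-deprotonation at C13 and alkylation of the cross-conjugated enolate from the face away from C5 of ring B should put the allyl group cis to H-6, the hindered tertiary alkoxide remaining unalkylated.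

Step 9
Reactants: 14 allyl cyclopentenone
Product: 16 isopropenyl ketone (isopropenyl on C7 cis to H-6 and to the allyl group), via bis-silyl enol ether 15 (not isolated)
Conditions: CH2=C(CH3)MgBr, CuBr·SMe2 (cat.), Me3SiCl, THF, −78 to −30 °C; then 1 M HCl
Reagents that add atoms: isopropenylmagnesium bromide, CC(=C)[Mg]Br
Why: Chlorosilane-accelerated conjugate addition of the alkenylcopper reagent to the ring-fusion β-carbon C7 should give the cis-fused hydrindanone (attack syn to H-6 and anti to C5), so that the isopropenyl and allyl groups end up on the same face.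

Step 10
Reactants: 16 isopropenyl ketone
Product: 17 bridged methylcyclohexene (bicyclo[3.2.1]octenone with C16(CH3)=C11H)
Conditions: second-generation Grubbs catalyst RuCl2(=CHPh)(H2IMes)(PCy3) (cat.), PhMe, 80 °C
Reagents that add atoms: none
Why: Ring-closing metathesis of the cis-1,3-related allyl and isopropenyl groups closes the six-membered ring C7–C16–C11–C12–C13–C6 with loss of ethylene; only the cis isomer can close and C13 can epimerise.

Step 11
Reactants: 17 bridged methylcyclohexene
Product: 18 norbornanone dimethyl ketal (C11 exo-1,1-dimethoxyethyl, C14 ketone)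
Conditions: PhI(OH)OTs, MeOH, 0 °C to rt
Reagents that add atoms: methanol, CO
Why: The trivalent-iodine electrophile adds to C11 of the C16=C11 double bond from the face opposite the C14–C15 ketone bridge while methanol adds to tertiary C16; iodobenzene then leaves from the equatorial C11–I bond with a concerted 1,2-shift of the antiperiplanar C16–C7 bond, so that C7 moves from C16 to C11 and C16 is expelled as a methoxy-stabilised cation that methanol traps as the dimethyl ketal. The closest known reaction type is the oxidative ring contraction of 1-methylcyclohexene to acetylcyclopentane with trivalent iodine or Tl(NO3)3, a semipinacol-type rearrangement. No ring is closed: the six-membered ring C7–C16–C11–C12–C13–C6 contracts to the cyclopentane C7–C11–C12–C13–C6 and the bicyclo[3.2.1]octane becomes the bicyclo[2.2.1]heptane. The only new stereocentre, C11, is fixed by inversion at the iodine-bearing carbon: C7 enters anti to the leaving group and H-11 stays endo, so the two-carbon side chain is exo, which is also the more stable epimer. The step needs migration of C7 rather than of methyl or C13 and reaction of the alkene rather than of the ketone or the tertiary alcohol; the equatorial C–I bond is antiperiplanar only to ring bonds, only the shift of C7 gives an oxygen-stabilised cation, and the hindered ketone should not enolise in methanol at room temperature.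

Step 12
Reactants: 18 norbornanone dimethyl ketal
Product: 20 acetyl diol (C14 hydroxyl exo), via ketal alcohol 19 (not isolated)
Conditions: NaBH4, MeOH, 0 °C to rt; then 1 M HCl, THF, rt
Reagents that add atoms: water, O
Why: Hydride should attack the C14 ketone from the endo face because the exo face is blocked by C5 on the one-carbon bridge (as in the reduction of camphor to isoborneol), giving the exo alcohol, and dilute acid then unmasks the methyl ketone.

Step 13
Reactants: 20 acetyl diol
Product: 21 isopropenyl diol
Conditions: Ph3PCH3Br, KOt-Bu (excess), THF, 0 to 50 °C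
Reagents that add atoms: methyltriphenylphosphonium bromide, C[P+](c1ccccc1)(c1ccccc1)c1ccccc1.[Br-]
Why: Wittig methylenation of the only carbonyl group turns the acetyl into the isopropenyl group; excess ylide covers the two hydroxyls and C11 keeps its more stable exo configuration.

Step 14
Reactants: 21 isopropenyl diol
Product: 22 target CNP0317598.2
Conditions: H2 (1 atm), RhCl(PPh3)3 (cat.), PhH/EtOH, rt
Reagents that add atoms: none
Why: Homogeneous hydrogenation of the 1,1-disubstituted alkene gives the isopropyl group without forming a stereocentre and should leave the secondary bromide untouched.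

Compound list
1 | (S)-Wieland–Miescher ketone, (8aS)-8a-methyl-3,4,8,8a-tetrahydronaphthalene-1,6(2H,7H)-dione | C[C@]12CCC(=O)C=C1CCCC2=O | starting material
2 | pyrrolidine dienamine of 1 (N on C7, C6=C7 and C4=C5) | C[C@]12CCC(N3CCCC3)=CC1=CCCC2=O | intermediate (not isolated)
3 | dienamine alcohol (C1 hydroxyl trans to the C10 methyl) | C[C@]12CCC(N3CCCC3)=CC1=CCC[C@H]2O | intermediate (not isolated)
4 | hydroxy enone, C1 hydroxyl axial and trans to the C10 methyl | C[C@]12CCC(=O)C=C1CCC[C@H]2O | intermediate
5 | bromo enone, C1 bromine equatorial and cis to the C10 methyl | C[C@]12CCC(=O)C=C1CCC[C@@H]2Br | intermediate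
6 | methylene dienone (C4=CH2) | C[C@]12CCC(=O)C=C1C(=C)CC[C@@H]2Br | intermediate
7 | C4 hydroperoxide (OOH cis to the C10 methyl) | C[C@]12CCC(=O)C=C1[C@](C)(OO)CC[C@@H]2Br | intermediate (not isolated)
8 | bromo enone with C4(CH3)OH, hydroxyl axial and cis to the C10 methyl | C[C@]12CCC(=O)C=C1[C@](C)(O)CC[C@@H]2Br | intermediate
9 | C4 triethylsilyl ether of 8 | C[C@]12CCC(=O)C=C1[C@](C)(O[Si](CC)(CC)CC)CC[C@@H]2Br | intermediate
10 | triethylsilyl enol ether (C6=C7–OSiEt3), H-5 trans to the C10 methyl | C[C@]12CCC(O[Si](CC)(CC)CC)=C[C@@H]1[C@](C)(O[Si](CC)(CC)CC)CC[C@@H]2Br | intermediate (not isolated)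
11 | silyl nitronate adduct at C6 | C[C@]12CCC(=O)[C@@H](CC(C)=[N+]([O-])O[Si](CC)(CC)CC)[C@@H]1[C@](C)(O[Si](CC)(CC)CC)CC[C@@H]2Br | intermediate (not isolated)
12 | hydroxy 1,4-diketone, trans-decalin with equatorial 2-oxopropyl on C6 | C[C@]12CCC(=O)[C@@H](CC(C)=O)[C@@H]1[C@](C)(O)CC[C@@H]2Br | intermediate
13 | tricyclic cyclopentenone (C14=O, C15=C7), H-6 trans to H-5 | C[C@]12CCC3=CC(=O)C[C@H]3[C@@H]1[C@](C)(O)CC[C@@H]2Br | intermediate
14 | C13-allyl cyclopentenone, allyl cis to H-6 | C[C@]12CCC3=CC(=O)[C@H](CC=C)[C@H]3[C@@H]1[C@](C)(O)CC[C@@H]2Br | intermediate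
15 | bis(trimethylsilyl) compound (C15=C14–OSiMe3, C4–OSiMe3) | C[C@]12CC[C@@]3(C(C)=C)C=C(O[Si](C)(C)C)[C@H](CC=C)[C@H]3[C@@H]1[C@](C)(O[Si](C)(C)C)CC[C@@H]2Br | intermediate (not isolated)
16 | isopropenyl ketone, C7 quaternary, isopropenyl cis to H-6 and to the allyl group | C[C@]12CC[C@@]3(C(C)=C)CC(=O)[C@H](CC=C)[C@H]3[C@@H]1[C@](C)(O)CC[C@@H]2Br | intermediate
17 | bridged methylcyclohexene, bicyclo[3.2.1]octenone with C16(CH3)=C11H | C[C@]12CC[C@@]3(C(C)=CC4)CC(=O)[C@H]4[C@H]3[C@@H]1[C@](C)(O)CC[C@@H]2Br | intermediate
18 | norbornanone with exo-1,1-dimethoxyethyl on C11 and C14 ketone | CC(OC)(OC)[C@@H]1C[C@@H]2[C@H]3[C@H]4[C@](C)(CC[C@@]31CC2=O)[C@@H](Br)CC[C@@]4(C)O | intermediate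
19 | ketal alcohol (C14 hydroxyl exo) | CC(OC)(OC)[C@@H]1C[C@@H]2[C@H]3[C@H]4[C@](C)(CC[C@@]31C[C@H]2O)[C@@H](Br)CC[C@@]4(C)O | intermediate (not isolated)
20 | acetyl diol (exo-acetyl on C11, exo hydroxyl on C14) | CC(=O)[C@@H]1C[C@@H]2[C@H]3[C@H]4[C@](C)(CC[C@@]31C[C@H]2O)[C@@H](Br)CC[C@@]4(C)O | intermediate
21 | isopropenyl diol | CC(=C)[C@@H]1C[C@@H]2[C@H]3[C@H]4[C@](C)(CC[C@@]31C[C@H]2O)[C@@H](Br)CC[C@@]4(C)O | intermediate
22 | CNP0317598.2 | CC(C)[C@@H]1C[C@@H]2[C@H]3[C@H]4[C@](C)(CC[C@@]31C[C@H]2O)[C@@H](Br)CC[C@@]4(C)O | target

Total step count: 14. Longest linear sequence: 14 steps (fully linear from 1).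

Steps most likely to fail

Step 11 (key step). Methanol may capture the iodonium or alkyliodane at both carbons (1,2-dimethoxylation), or the ketone oxygen may take part, before the C7 shift occurs. The fallback sets out from 17 and comes back at 18 and runs the same contraction as a stepwise pinacol-type rearrangement. Dihydroxylation of 17 with OsO4 (cat.) and N-methylmorpholine N-oxide from the face opposite the ketone bridge should give the cis-diol F1. The secondary hydroxyl alone is mesylated (MsCl, pyridine) to the monomesylate F2. KOt-Bu in THF then triggers the semipinacol shift of C7, anti to the mesylate, to the acetyl diketone F3. HC(OMe)3/MeOH with pyridinium p-toluenesulfonate ketalises the less hindered methyl ketone and returns 18.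

Step 10. Ring closure may be slow because the isopropenyl group sits on the quaternary C7, so catalyst decay and intermolecular metathesis of the allyl group can take over. The fallback sets out from 13 and comes back at 22; it builds the six-membered ring by a radical cyclisation and still contracts it. Compound 13 is alkylated at C13 with prenyl bromide (LiN(i-Pr)2) to the prenyl enone F4. Shi epoxidation, with the ketone enantiomer that gives the 11R epoxide, leads to the epoxide F5. Cp2TiCl (trivalent titanium, from Cp2TiCl2 and Zn) opens it to the tertiary C16 radical, which adds 6-exo to the enone β-carbon C7 to give the gem-dimethyl bicyclic alcohol F6 with an equatorial C11 hydroxyl. Its mesylate F7 is solvolysed in (CF3)2CHOH with excess Et3SiH: a Wagner–Meerwein shift of C7 contracts the ring and the tertiary cation is reduced, giving the isopropyl ketone F8. NaBH4 then gives 22.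

Step 4. Oxygen capture by the delocalised radical may show poor regio- or facial selectivity, or the methylene group may simply be reduced. The fallback sets out from 6 and comes back at 8. Hydrogenation of the exocyclic methylene (H2, RhCl(PPh3)3) gives the 4-methyl enone F9 as a mixture of C4 epimers. It is converted with t-BuMe2SiOTf/Et3N into the dienol silyl ether F10. Rubottom-type γ-oxidation with dimethyldioxirane, attacking C4 axially, returns 8.

Further compounds
F1 | step 11 | cis-diol (C16 and C11 hydroxyls on the face opposite the ketone bridge) | C[C@]12CC[C@@]3([C@](C)(O)[C@H](O)C4)CC(=O)[C@H]4[C@H]3[C@@H]1[C@](C)(O)CC[C@@H]2Br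
F2 | step 11 | C11 monomesylate of F1 | C[C@]12CC[C@@]3([C@](C)(O)[C@H](OS(C)(=O)=O)C4)CC(=O)[C@H]4[C@H]3[C@@H]1[C@](C)(O)CC[C@@H]2Br
F3 | step 11 | acetyl diketone (exo-acetyl on C11, C14 ketone) | CC(=O)[C@@H]1C[C@@H]2[C@H]3[C@H]4[C@](C)(CC[C@@]31CC2=O)[C@@H](Br)CC[C@@]4(C)O
F4 | step 10 | C13-prenyl cyclopentenone | C[C@]12CCC3=CC(=O)[C@H](CC=C(C)C)[C@H]3[C@@H]1[C@](C)(O)CC[C@@H]2Br
F5 | step 10 | prenyl epoxide (11R) | C[C@]12CCC3=CC(=O)[C@H](C[C@H]4OC4(C)C)[C@H]3[C@@H]1[C@](C)(O)CC[C@@H]2Br
F6 | step 10 | gem-dimethyl bicyclo[3.2.1]octanol (C11 hydroxyl equatorial) | C[C@]12CC[C@@]3(C(C)(C)[C@H](O)C4)CC(=O)[C@H]4[C@H]3[C@@H]1[C@](C)(O)CC[C@@H]2Br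
F7 | step 10 | mesylate of F6 | C[C@]12CC[C@@]3(C(C)(C)[C@H](OS(C)(=O)=O)C4)CC(=O)[C@H]4[C@H]3[C@@H]1[C@](C)(O)CC[C@@H]2Br
F8 | step 10 | isopropyl ketone (exo-isopropyl on C11, C14 ketone) | CC(C)[C@@H]1C[C@@H]2[C@H]3[C@H]4[C@](C)(CC[C@@]31CC2=O)[C@@H](Br)CC[C@@]4(C)O
F9 | step 4 | 4-methyl enone (C4 epimers) | C[C@]12CCC(=O)C=C1C(C)CC[C@@H]2Br
F10 | step 4 | dienol tert-butyldimethylsilyl ether (C6=C7, C4=C5) | C[C@]12CCC(O[Si](C)(C)C(C)(C)C)=CC1=C(C)CC[C@@H]2Br
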